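## The problem

The target is a flavanone: a chroman-4-one in which ring A is fused to the pyranone ring C and C2 carries the phenyl ring B. Ring A (C4a, C5, C6, C7, C8, C8a) has no hydrogen left. Oxygen sits on C5 (free OH), C7 (OMe) and C8a (ring oxygen O1); carbon sits on C4a (the C4 carbonyl), C6 and C8, which bear two identical 2-hydroxy-5-(2-hydroxybenzyl)benzyl arms (rings D and E). A synthesis must therefore place six substituents in a fixed order on one benzene ring. It must also tell the methylated O7 from the free O5, although both are flanked by the same arms.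

C2 (S) is the only stereocentre, so nothing in the molecule can relay chirality to it and a catalyst has to set it. It is also labile: base, or heat once the 5-OH is free, opens ring C by retro-oxa-Michael reaction to the achiral 2'-hydroxychalcone. It is best set late and kept away from base afterwards.

Five phenols, five electron-rich rings and the o-hydroxybenzyl–arene links (which can leave as o-quinone methides) exclude oxidants, hot protic acid and any late electrophilic substitution in which rings D and E would compete with ring A.

The feature that opens the route is the strict O–C–O–C–O–C alternation around ring A, with the same arm on C6 and C8. A vinylketene/ynol ether benzannulation writes exactly this pattern, and both annulation partners can be drawn from a single ynol ether.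

## Retrosynthesis

**Ether cleavage (28 from 27).** The last operation cuts five O–C bonds: the four isopropyl ethers on rings D and E and the methyl ether on O5. One boron-halide treatment should do all five, since secondary alkyl aryl ethers and a methyl ether chelated to the C4 carbonyl fall under conditions that leave an unchelated aryl methyl ether (O7) in place. Acetal protection of the arm phenols was set aside because it would not survive the Lewis acid needed to acylate ring A. Benzyl ethers were set aside because their Lewis-acid cleavage releases benzyl cations beside five electron-rich rings. Compound 27 is no simpler in skeleton, but every phenol is masked by a group that tolerates organometallics, 140 °C and Lewis acid. The forward step must not erode C2, which argues for acid and against base.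

**Ring B (27 from 25 and 26).** Cutting the C2–aryl bond leads to the achiral chromone 25 and phenylboronic acid 26. The neighbouring cut at O1–C2, an oxa-Michael closure of a 2'-hydroxychalcone, was weighed and rejected. That closure is reversible and, for chalcones without an activating group on C3, its catalytic versions are only modestly selective. Carbometalation of a chromone is an irreversible C–C bond formation with well-developed chiral ligands. The precursor loses the stereocentre and six carbons. The forward reaction must deliver phenyl to one face of a hindered, electron-rich enone.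

**Ring C (25 from 23 from 21).** The chromone is opened at O1–C2 and C2–C3, C2 being a one-carbon unit from a formamide acetal, to give methyl ketone 23. The C4a–C4 bond is then cut by a retro-Friedel–Crafts acetylation to phenol 21. In 21 the future C4a is the only ring carbon bearing hydrogen and lies ortho to the only free hydroxyl. Neither the site of acylation nor the oxygen that closes ring C is therefore open to choice. The forward steps only need to outpace acylation of the much less nucleophilic arm rings.

**Ring A (21 from 16 and 14).** Three ring bonds are cut at once: C8a–C8, C7–C6 and C8a–C4a. Cyclobutenone 16 supplies C8a, C4a, C5 and C6 with the C5 methoxy group and the C6 arm. Ynol ether 14 supplies C7 with its methoxy group and C8 with its arm. The neighbouring approach, double C-benzylation of a ready-made phloroglucinol, offers three nucleophilic ring positions plus the arm rings and no handle to stop at the 6,8-pattern. Here every substituent is fixed by the connectivity of the two partners. Both precursors are acyclic or four-membered, carry one arm each and are made from the same ynol ether. The forward reaction must open a donor-substituted cyclobutenone thermally and combine the resulting vinylketene with 14 in one regiochemical sense.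

**Cyclobutenone (16 from 14 and 15).** The four-membered ring is cut into ynol ether 14 and ketene 15, a [2+2] retron. Of the two bonds formed, the one from the ketene CH2 to the methoxy-bearing carbon survives as C5–C4a of ring A. This makes 14 the only advanced intermediate that feeds the key step, and it is used twice.

**Ynol ether (14 from 12 and 9).** The propargylic C–C bond is cut to methoxyacetylene 12 and benzylic bromide 9. A methoxy ynol ether is chosen because its oxygen substituent is already the C7 (and C5) methyl group. It also has no β-hydrogen on the alkoxy group, so the thermal retro-ene loss of alkene that limits ethoxy and tert-butoxy alkynes is impossible.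

**Arm (9 from 8 from 7 from 3 and 5).** The diarylmethane C(sp3)–C(sp2) bond is cut to benzylic chloride 3, used as its zinc reagent 6, and aryl bromide 5. Carrying the future benzylic carbon as a methyl ester lets the organozinc coupling proceed without a protecting step, since an aldehyde would be attacked. Reduction to 8 and bromination then give 9.

**Starting materials.** Compound 3 comes from 2-hydroxybenzyl alcohol 1 through its isopropyl ether 2. Compound 5 comes from methyl 5-bromosalicylate 4. Compound 12 comes from chloroacetaldehyde dimethyl acetal 10 by double elimination.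

## Roads not taken

**Alternative 1:** The cut is made at the two bonds that join the benzylic CH2 groups of rings E to C5'' of rings D, on a flavanone that already holds its stereocentre. In the forward direction the bis(aryl bromide) A2 and two equivalents of the N-hydroxyphthalimide ester A3 would be joined by a nickel-catalysed, decarboxylative cross-electrophile coupling at a cathode. This would give A1, the tetrakis(methoxymethyl) ether of 28.

- Merits: both outer rings are attached late under mild conditions from a cheap arylacetic acid derivative, and ring E can be varied for analogues. In modularity this road is better than the chosen one, and it avoids the early organozinc sequence.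
- Weak points: the hard part of the molecule is untouched, because A2 already contains the hexasubstituted ring A with two regiodefined benzyl groups, and making A2 needs a solution of the kind proposed here. Two couplings must succeed on one molecule. The aryl ketone and chelated phenol face a reducing electrode, with risk of ketyl chemistry and of cathodically generated base opening ring C and racemising C2. Benzylic radical dimerisation and protodebromination compete.
- Comparison: the chosen plan finishes the arms before ring A exists. Its one demanding step then runs on achiral, robust material, and the stereocentre never meets reducing or basic conditions.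

**Alternative 2:** The cut is C2–C3. The symmetric diazoketone A5, flanked by two O-benzyl groups, would be decomposed by a dirhodium carbenoid catalyst with chiral carboxylate ligands. The carbenoid at C3 would insert into a benzylic C–H bond of one benzyl ether to give A4, closing ring C and setting C2. The second benzyl ether stays on O5.

- Merits: the local symmetry of ring A removes any regiochemical question. The phenyl ring and the stereocentre come from a protecting group. O5 (benzyl) and O7 (methyl) are distinct from the outset, so the endgame needs no boron halide. In that respect, and in steps after ring A, it is better than the chosen plan.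
- Weak points: the closure is a six-membered insertion, while such carbenoids prefer five-membered transition states. The five-membered option here is attack of the ether oxygen on the carbenoid, giving an oxonium ylide that rearranges by benzyl shift to a benzofuranone. Carbenoids from terminal diazoketones carry no donor group and are the least enantioselective class. The arm rings invite Buchner-type side reactions. A5 also still needs the hexasubstituted ring.
- Comparison: the chosen plan spends three steps on ring C (acetylation, chromone formation, arylation). Each has close precedent, and the stereocentre comes from an established catalytic reaction.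

**Alternative 3:** The cuts are C4a–C4, C4–C3 and O1–C2. The 2-iodoresorcinol A7 and phenylacetylene A8 would be combined in a palladium-catalysed carbonylative annulation to give flavone A6.

- Merits: three bonds and ring C form in one operation. A7 is symmetric, so either hydroxyl closes to the same product. The iodine could be placed at the single free position of a resorcinol analogous to 21. To reach the ring C skeleton with the phenyl in place, this road takes one step against three and is better on step economy.
- Weak points: the product has C2 as an sp2 carbon. The stereocentre would then need an enantioselective reduction of the C2=C3 bond of a 5-hydroxyflavone, which is far less developed than conjugate arylation of chromones and tends to over-reduce to the flavan-4-ol. Oxidative addition into an electron-rich, doubly ortho-oxygenated carbon–iodine bond is slow. Direct alkynylation without carbonylation (leading to a benzofuran) and five-membered closure to the aurone compete.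
- Comparison: the chosen plan keeps C2 unsubstituted in chromone 25, so the phenyl group and the stereocentre arrive together in one better-precedented step.

Key step: step 10

Assumption: the sense of induction of the t-BuPyOx–palladium catalyst on chromone 25 is taken to follow that known for cyclic enones, which makes the (R)-ligand the one expected to give 2S; the ligand antipode is equally accessible.

Abbreviation used in names: Ar = 2-isopropoxy-5-(2-isopropoxybenzyl)phenyl, so ArCH2 is the protected arm.

## Route

Step 1
Reactants: 1 2-hydroxybenzyl alcohol
Product: 2 (2-isopropoxyphenyl)methanol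
Conditions: 2-bromopropane, K2CO3, DMF, 60 °C
Reagents that add atoms: 2-bromopropane, CC(C)Br
Why: Williamson ether synthesis; K2CO3 forms the phenoxide while the benzylic alcohol stays protonated, so alkylation should be selective for the phenol oxygen. The isopropyl ether survives organometallics, heat and BF3 and falls to BCl3 at the end.

Step 2
Reactants: 2 (2-isopropoxyphenyl)methanol
Product: 3 1-(chloromethyl)-2-isopropoxybenzene
Conditions: SOCl2, CH2Cl2, 0 °C to rt
Reagents that add atoms: thionyl chloride, O=S(Cl)Cl
Why: Chlorodehydroxylation of a benzylic alcohol through its chlorosulfite; the chloride is preferred to the bromide because benzylic chlorides give less Wurtz homocoupling on zinc insertion.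

Step 3
Reactants: 4 methyl 5-bromo-2-hydroxybenzoate
Product: 5 methyl 5-bromo-2-isopropoxybenzoate
Conditions: 2-bromopropane, K2CO3, DMF, 70 °C
Reagents that add atoms: 2-bromopropane, CC(C)Br
Why: Williamson etherification of the hydrogen-bonded salicylate phenol, which needs DMF and mild heating; the ester is inert to carbonate.

Step 4
Reactants: 3 1-(chloromethyl)-2-isopropoxybenzene; 5 methyl 5-bromo-2-isopropoxybenzoate
Product: 7 methyl 2-isopropoxy-5-(2-isopropoxybenzyl)benzoate, via benzylzinc chloride 6 (not isolated)
Conditions: Zn dust, LiCl, THF, 25 °C; then 5, Pd(OAc)2 (1 mol%), SPhos (2 mol%), THF, 25 °C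
Reagents that add atoms: none
Why: LiCl-promoted zinc insertion into the benzylic chloride gives 6, which undergoes Negishi coupling with the aryl bromide to form the diarylmethane bond. Benzylzinc reagents tolerate a methyl ester, which is why the carbonyl is carried at the ester level.

Step 5
Reactants: 7 methyl 2-isopropoxy-5-(2-isopropoxybenzyl)benzoate
Product: 8 [2-isopropoxy-5-(2-isopropoxybenzyl)phenyl]methanol
Conditions: LiAlH4, THF, 0 °C
Reagents that add atoms: none
Why: Hydride reduction of an aryl ester to the benzylic alcohol; the ethers and the diarylmethane are inert.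

Step 6
Reactants: 8 [2-isopropoxy-5-(2-isopropoxybenzyl)phenyl]methanol
Product: 9 2-(bromomethyl)-1-isopropoxy-4-(2-isopropoxybenzyl)benzene
Conditions: PBr3, CH2Cl2, 0 °C
Reagents that add atoms: phosphorus tribromide, BrP(Br)Br
Why: Bromodehydroxylation by SN2 displacement on the activated phosphite ester; the electron-rich benzylic bromide should be used without storage.

Step 7
Reactants: 10 chloroacetaldehyde dimethyl acetal
Product: 12 methoxyacetylene, via sodium methoxyacetylide 11 (not isolated)
Conditions: NaNH2 (3 equiv), liq. NH3, –33 °C; NH3 evaporated; sat. aq. NaCl, –70 °C; distilled into cold THF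
Reagents that add atoms: none
Why: Amide base removes methanol and then hydrogen chloride from the chloroacetal in two eliminations, and the third equivalent holds the alkyne as acetylide 11 until cold brine releases the volatile product. This is the standard preparation of alkoxyacetylenes.

Step 8
Reactants: 12 methoxyacetylene; 9 2-(bromomethyl)-1-isopropoxy-4-(2-isopropoxybenzyl)benzene
Product: 14 1-methoxy-3-[2-isopropoxy-5-(2-isopropoxybenzyl)phenyl]prop-1-yne, via lithium methoxyacetylide 13 (not isolated)
Conditions: n-BuLi, THF, –78 °C; then 9, HMPA, –78 to 0 °C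
Reagents that add atoms: none
Why: Deprotonation gives acetylide 13 free of amine and alkoxide, and SN2 alkylation by the benzylic bromide in THF/HMPA forms the propargylic C–C bond. Low temperature and only a modest excess of 13 guard against base-mediated propargyl-to-allenyl isomerisation.

Step 9
Reactants: 14 1-methoxy-3-[2-isopropoxy-5-(2-isopropoxybenzyl)phenyl]prop-1-yne; 15 ketene
Product: 16 3-methoxy-2-(ArCH2)cyclobut-2-en-1-one
Conditions: ketene gas (from acetone pyrolysis, excess), CH2Cl2, 0 °C to rt
Reagents that add atoms: none
Why: Thermal ketene–alkyne [2+2] cycloaddition; the nucleophilic β-carbon of the ynol ether attacks the ketene carbonyl carbon, so the arm ends on C2 and the methoxy group on C3. This is the usual outcome of ketene with alkoxyalkynes.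

Step 10
Reactants: 16 3-methoxy-2-(ArCH2)cyclobut-2-en-1-one; 14 1-methoxy-3-[2-isopropoxy-5-(2-isopropoxybenzyl)phenyl]prop-1-yne
Product: 21 3,5-dimethoxy-2,4-bis(ArCH2)phenol, via vinylketene 17 (not isolated), via 4-vinylcyclobutenone 18 (not isolated), via dienylketene 19 (not isolated), via cyclohexadienone 20 (not isolated)
Conditions: 14 (1.2 equiv), degassed toluene, 110 to 140 °C, sealed tube
Reagents that add atoms: none
Why: Danheiser benzannulation: 4π electrocyclic opening of 16 gives vinylketene 17, whose ketene C=C adds the ynol ether in a polar [2+2] to give 18; a second 4π opening gives dienylketene 19, 6π electrocyclisation gives dienone 20, and tautomerisation gives phenol 21. The closest known reaction type is the annulation of alkyl-substituted cyclobutenones with alkoxy- and siloxyalkynes to resorcinol monoethers; the 3-methoxy group on the cyclobutenone is the added element that turns the resorcinol into a phloroglucinol. Ring A closes by disrotatory 6π electrocyclisation of the dienylketene isomer with ketene and vinyl groups cis, forming C8a–C4a; the transient four-membered ring closes by ketene–alkyne [2+2]. No stereocentre is formed. The step needs regioselectivity in the [2+2]: the polarised ynol ether secures it, because its arm-bearing β-carbon is the nucleophilic end and bonds to the ketene carbonyl carbon (future C8a), which places the methoxy carbon at C7 between the two arms. The wrong dienylketene geometry cannot cyclise but can return to 18, so it should not divert material. The methoxy ynol ether cannot fragment by retro-ene reaction and the isopropyl ethers are inert at this temperature; a slight excess of 14 keeps 17 from acylating the product phenol.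

Step 11
Reactants: 21 3,5-dimethoxy-2,4-bis(ArCH2)phenol
Product: 23 1-[2-hydroxy-4,6-dimethoxy-3,5-bis(ArCH2)phenyl]ethan-1-one, via difluoroboron chelate 22 (not isolated)
Conditions: Ac2O, BF3·OEt2, CH2Cl2, 0 °C to rt; then aq. NaOAc, MeOH, 50 °C
Reagents that add atoms: acetic anhydride, CC(=O)OC(C)=O
Why: Friedel–Crafts acetylation (direct or by boron-assisted Fries shift of the O-acetate) at the only unsubstituted ring carbon, which is ortho to the hydroxyl and ortho and para to methoxy groups. The phloroglucinol nucleus is far more nucleophilic than the alkoxybenzene rings of the arms, and chelate 22 shields the product until hydrolysis.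

Step 12
Reactants: 23 1-[2-hydroxy-4,6-dimethoxy-3,5-bis(ArCH2)phenyl]ethan-1-one
Product: 25 5,7-dimethoxy-6,8-bis(ArCH2)-4H-chromen-4-one, via dimethylaminoenone 24 (not isolated)
Conditions: Me2NCH(OMe)2, toluene, 100 °C; then conc. HCl, CH2Cl2, rt
Reagents that add atoms: N,N-dimethylformamide dimethyl acetal, COC(OC)N(C)C
Why: Condensation of the methyl ketone with the formamide acetal gives enaminone 24; acid then drives addition–elimination by the ortho phenol with loss of dimethylamine, closing ring C. This is the standard enaminone route to 3-unsubstituted chromones.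

Step 13
Reactants: 25 5,7-dimethoxy-6,8-bis(ArCH2)-4H-chromen-4-one; 26 phenylboronic acid
Product: 27 (2S)-5,7-dimethoxy-6,8-bis(ArCH2)-2-phenylchroman-4-one
Conditions: Pd(OCOCF3)2 (5 mol%), (R)-t-BuPyOx [(R)-4-tert-butyl-2-(pyridin-2-yl)-4,5-dihydrooxazole] (6 mol%), NH4PF6 (30 mol%), H2O (5 equiv), ClCH2CH2Cl, 60 °C
Reagents that add atoms: none
Why: Palladium-catalysed asymmetric conjugate addition of an arylboronic acid to a chromone: transmetalation, enantio-determining carbopalladation of C2=C3 by the PyOx-ligated phenylpalladium cation, then protonolysis of the palladium enolate. The tert-butyl oxazoline differentiates the enone faces, and the (R)-ligand is expected to give 2S; the medium is not basic, so the product should not open.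

Step 14
Reactants: 27 (2S)-5,7-dimethoxy-6,8-bis(ArCH2)-2-phenylchroman-4-one
Product: 28 (2S)-5-hydroxy-6,8-bis[2-hydroxy-5-(2-hydroxybenzyl)benzyl]-7-methoxy-2-phenylchroman-4-one, 5''-(2''''-hydroxybenzyl)uvarinol
Conditions: BCl3 (10 equiv), CH2Cl2, –78 to 0 °C; MeOH, then water
Reagents that add atoms: none
Why: Lewis-acid ether cleavage: BCl3 removes the four isopropyl aryl ethers and, through the six-membered chelate with the C4 carbonyl, the 5-O-methyl group, while the unchelated 7-O-methyl ether is expected to stay. Acidic, base-free conditions avoid the retro-oxa-Michael opening that would racemise C2.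

## Compound list

1 | 2-hydroxybenzyl alcohol | OCc1ccccc1O | starting material
2 | (2-isopropoxyphenyl)methanol | CC(C)Oc1ccccc1CO | intermediate
3 | 1-(chloromethyl)-2-isopropoxybenzene | CC(C)Oc1ccccc1CCl | intermediate
4 | methyl 5-bromo-2-hydroxybenzoate | COC(=O)c1cc(Br)ccc1O | starting material
5 | methyl 5-bromo-2-isopropoxybenzoate | COC(=O)c1cc(Br)ccc1OC(C)C | intermediate
6 | (2-isopropoxybenzyl)zinc chloride | CC(C)Oc1ccccc1C[Zn]Cl | intermediate (not isolated)
7 | methyl 2-isopropoxy-5-(2-isopropoxybenzyl)benzoate | COC(=O)c1cc(Cc2ccccc2OC(C)C)ccc1OC(C)C | intermediate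
8 | [2-isopropoxy-5-(2-isopropoxybenzyl)phenyl]methanol | OCc1cc(Cc2ccccc2OC(C)C)ccc1OC(C)C | intermediate
9 | 2-(bromomethyl)-1-isopropoxy-4-(2-isopropoxybenzyl)benzene | BrCc1cc(Cc2ccccc2OC(C)C)ccc1OC(C)C | intermediate
10 | chloroacetaldehyde dimethyl acetal (2-chloro-1,1-dimethoxyethane) | COC(CCl)OC | starting material
11 | sodium methoxyacetylide | COC#C[Na] | intermediate (not isolated)
12 | methoxyacetylene (methoxyethyne) | COC#C | intermediate
13 | lithium methoxyacetylide | COC#C[Li] | intermediate (not isolated)
14 | 1-methoxy-3-[2-isopropoxy-5-(2-isopropoxybenzyl)phenyl]prop-1-yne | COC#CCc1cc(Cc2ccccc2OC(C)C)ccc1OC(C)C | intermediate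
15 | ketene | C=C=O | starting material (generated from acetone immediately before use)
16 | 3-methoxy-2-{[2-isopropoxy-5-(2-isopropoxybenzyl)phenyl]methyl}cyclobut-2-en-1-one | COC1=C(Cc2cc(Cc3ccccc3OC(C)C)ccc2OC(C)C)C(=O)C1 | intermediate
17 | 3-methoxy-2-(ArCH2)buta-1,3-dien-1-one (vinylketene) | C=C(OC)C(Cc1cc(Cc2ccccc2OC(C)C)ccc1OC(C)C)=C=O | intermediate (not isolated)
18 | 3-methoxy-4-(1-methoxyvinyl)-2,4-bis(ArCH2)cyclobut-2-en-1-one (racemic) | COC1=C(Cc2cc(Cc3ccccc3OC(C)C)ccc2OC(C)C)C(=O)C1(Cc1cc(Cc2ccccc2OC(C)C)ccc1OC(C)C)C(=C)OC | intermediate (not isolated)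
19 | (3E)-3,5-dimethoxy-2,4-bis(ArCH2)hexa-1,3,5-trien-1-one (dienylketene) | C=C(OC)/C(Cc1cc(Cc2ccccc2OC(C)C)ccc1OC(C)C)=C(/OC)C(Cc1cc(Cc2ccccc2OC(C)C)ccc1OC(C)C)=C=O | intermediate (not isolated)
20 | 3,5-dimethoxy-2,4-bis(ArCH2)cyclohexa-2,4-dien-1-one | COC1=C(Cc2cc(Cc3ccccc3OC(C)C)ccc2OC(C)C)C(OC)=C(Cc2cc(Cc3ccccc3OC(C)C)ccc2OC(C)C)C(=O)C1 | intermediate (not isolated)
21 | 3,5-dimethoxy-2,4-bis{[2-isopropoxy-5-(2-isopropoxybenzyl)phenyl]methyl}phenol | COc1cc(O)c(Cc2cc(Cc3ccccc3OC(C)C)ccc2OC(C)C)c(OC)c1Cc1cc(Cc2ccccc2OC(C)C)ccc1OC(C)C | intermediate
22 | difluoroboron chelate of ketone 23 (O,O-chelate of the phenoxide and acetyl oxygen) | CC1=[O+][B-](F)(F)Oc2c(Cc3cc(Cc4ccccc4OC(C)C)ccc3OC(C)C)c(OC)c(Cc3cc(Cc4ccccc4OC(C)C)ccc3OC(C)C)c(OC)c12 | intermediate (not isolated)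
23 | 1-[2-hydroxy-4,6-dimethoxy-3,5-bis(ArCH2)phenyl]ethan-1-one | CC(=O)c1c(O)c(Cc2cc(Cc3ccccc3OC(C)C)ccc2OC(C)C)c(OC)c(Cc2cc(Cc3ccccc3OC(C)C)ccc2OC(C)C)c1OC | intermediate
24 | (E)-3-(dimethylamino)-1-[2-hydroxy-4,6-dimethoxy-3,5-bis(ArCH2)phenyl]prop-2-en-1-one | CN(C)/C=C/C(=O)c1c(O)c(Cc2cc(Cc3ccccc3OC(C)C)ccc2OC(C)C)c(OC)c(Cc2cc(Cc3ccccc3OC(C)C)ccc2OC(C)C)c1OC | intermediate (not isolated)
25 | 5,7-dimethoxy-6,8-bis(ArCH2)-4H-chromen-4-one | COc1c(Cc2cc(Cc3ccccc3OC(C)C)ccc2OC(C)C)c(OC)c2c(c1Cc1cc(Cc3ccccc3OC(C)C)ccc1OC(C)C)occc2=O | intermediate
26 | phenylboronic acid | OB(O)c1ccccc1 | starting material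
27 | (2S)-5,7-dimethoxy-6,8-bis(ArCH2)-2-phenylchroman-4-one | COc1c(Cc2cc(Cc3ccccc3OC(C)C)ccc2OC(C)C)c(OC)c2c(c1Cc1cc(Cc3ccccc3OC(C)C)ccc1OC(C)C)O[C@H](c1ccccc1)CC2=O | intermediate
28 | (2S)-5-hydroxy-6,8-bis[2-hydroxy-5-(2-hydroxybenzyl)benzyl]-7-methoxy-2-phenylchroman-4-one | COc1c(Cc2cc(Cc3ccccc3O)ccc2O)c(O)c2c(c1Cc1cc(Cc3ccccc3O)ccc1O)O[C@H](c1ccccc1)CC2=O | target

## Step count and least certain steps

Total: 14 steps. Longest linear sequence: 12 steps (1, 2, 3, 7, 8, 9, 14, 16, 21, 23, 25, 27, 28, through steps 1, 2, 4, 5, 6, 8, 9, 10, 11, 12, 13, 14).

**Step 10 (key step).**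
- Risk: slow first ring opening. The 3-methoxy enone of 16 is a stabilised vinylogous ester, so the temperature needed may be high enough for the ynol ether to oligomerise or be hydrated by adventitious water before it is intercepted.
- Risk: acylation of the product phenol by vinylketene 17, which a methanolic KOH treatment of the crude product would reverse.
- Fallback: generate vinylketene 17 at room temperature by photochemical Wolff rearrangement, the diazo ketone variant of the same annulation. It sets out from bromide 9 and ynol ether 14 and returns at 21.
  - 3-Methoxybut-3-en-2-one F1 is prepared from commercial 3,3-dimethoxybutan-2-one by acid-catalysed loss of methanol.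
  - F1 is deprotonated with LiN(i-Pr)2 at –78 °C and alkylated with 9 to give 2-methoxy-5-Ar-pent-1-en-3-one F2.
  - Detrifluoroacetylative diazo transfer follows: LiN(SiMe3)2 and 2,2,2-trifluoroethyl trifluoroacetate give the trifluoroacetyl diketone F3, and MsN3 with Et3N gives 4-diazo-2-methoxy-5-Ar-pent-1-en-3-one F4.
  - Irradiation of F4 with 14 (300 nm, ClCH2CH2Cl, rt, then 80 °C) should expel nitrogen and shift the 1-methoxyvinyl group to give 17, which continues through 18, 19 and 20 to 21.

**Step 8.**
- Risk: sluggish alkylation of the weakly nucleophilic alkoxyacetylide, and base-mediated isomerisation of the doubly activated benzylic-propargylic CH2 of 14 to the allenyl ether.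
- Fallback: replace SN2 by cross-coupling, setting out from 13 and 9 and returning at 14. Acetylide 13 is quenched with Bu3SnCl to give tributyl(methoxyethynyl)stannane F5. Stille coupling of F5 with 9 (Pd(PPh3)4, THF, 60 °C) forms the same C–C bond under neutral conditions.

**Step 9.**
- Risk: ketene dimerises and polymerises faster than it adds to a hindered internal ynol ether, and the product enol ether may hydrolyse to the cyclobutane-1,3-dione on work-up.
- Fallback: use the more electrophilic dichloroketene, setting out from 14 and returning at 16. Trichloroacetyl chloride and Zn(Cu) in Et2O should give 4,4-dichloro-3-methoxy-2-(ArCH2)cyclobut-2-en-1-one F6. Reductive dechlorination (Zn, AcOH, TMEDA, EtOH) then gives 16.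

**Step 13.**
- Risk: low conversion, because the 5,7-dimethoxy groups make the chromone a poor acceptor and the C8 arm crowds O1. Protodeboronation and insufficient facial selectivity are also possible.
- Fallback: set C2 by oxa-Michael closure of an activated alkylidene β-ketoester, setting out from 23 and returning at 27.
  - The enolate of 23 (LiN(SiMe3)2, 3 equiv) is acylated with di-tert-butyl dicarbonate to give tert-butyl β-ketoester F7.
  - Knoevenagel condensation with benzaldehyde (piperidine, AcOH, molecular sieves) gives benzylidene β-ketoester F8.
  - A cinchona-derived bifunctional thiourea, with quinine or quinidine backbone chosen for the 2S sense, should close ring C to tert-butyl (2S)-4-oxo-2-phenylchromane-3-carboxylate F9.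
  - TsOH in toluene at 80 °C removes the ester by loss of isobutene and decarboxylation to give 27.

**Step 14.**
- Risk: partial racemisation by Lewis-acid-assisted opening of ring C during the long exposure needed for five cleavages. Cleavage of the twisted 7-methoxy group and ring isopropylation are further risks.
- Fallback: reverse the order so that no Lewis acid meets the stereocentre, setting out from 25 and returning at 28. BCl3 treatment of chromone 25 gives 5-hydroxy-6,8-bis[2-hydroxy-5-(2-hydroxybenzyl)benzyl]-7-methoxy-4H-chromen-4-one F10. The aqueous palladium-catalysed conjugate addition of 26 under the conditions of step 13, which is expected to tolerate free phenols, is then the last step and gives 28 directly.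

## Further compounds

F1 | step 10 | 3-methoxybut-3-en-2-one | C=C(OC)C(C)=O
F2 | step 10 | 2-methoxy-5-[2-isopropoxy-5-(2-isopropoxybenzyl)phenyl]pent-1-en-3-one | C=C(OC)C(=O)CCc1cc(Cc2ccccc2OC(C)C)ccc1OC(C)C
F3 | step 10 | 1,1,1-trifluoro-5-methoxy-3-{[2-isopropoxy-5-(2-isopropoxybenzyl)phenyl]methyl}hex-5-ene-2,4-dione | C=C(OC)C(=O)C(Cc1cc(Cc2ccccc2OC(C)C)ccc1OC(C)C)C(=O)C(F)(F)F
F4 | step 10 | 4-diazo-2-methoxy-5-[2-isopropoxy-5-(2-isopropoxybenzyl)phenyl]pent-1-en-3-one | C=C(OC)C(=O)C(=[N+]=[N-])Cc1cc(Cc2ccccc2OC(C)C)ccc1OC(C)C
F5 | step 8 | tributyl(methoxyethynyl)stannane | CCCC[Sn](CCCC)(CCCC)C#COC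
F6 | step 9 | 4,4-dichloro-3-methoxy-2-{[2-isopropoxy-5-(2-isopropoxybenzyl)phenyl]methyl}cyclobut-2-en-1-one | COC1=C(Cc2cc(Cc3ccccc3OC(C)C)ccc2OC(C)C)C(=O)C1(Cl)Cl
F7 | step 13 | tert-butyl 3-[2-hydroxy-4,6-dimethoxy-3,5-bis(ArCH2)phenyl]-3-oxopropanoate | CC(C)(C)OC(=O)CC(=O)c1c(O)c(Cc2cc(Cc3ccccc3OC(C)C)ccc2OC(C)C)c(OC)c(Cc2cc(Cc3ccccc3OC(C)C)ccc2OC(C)C)c1OC
F8 | step 13 | tert-butyl 2-[2-hydroxy-4,6-dimethoxy-3,5-bis(ArCH2)benzoyl]-3-phenylprop-2-enoate (E/Z mixture) | CC(C)(C)OC(=O)C(=Cc1ccccc1)C(=O)c1c(O)c(Cc2cc(Cc3ccccc3OC(C)C)ccc2OC(C)C)c(OC)c(Cc2cc(Cc3ccccc3OC(C)C)ccc2OC(C)C)c1OC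
F9 | step 13 | tert-butyl (2S)-5,7-dimethoxy-4-oxo-2-phenyl-6,8-bis(ArCH2)chromane-3-carboxylate (C3 epimers) | COc1c(Cc2cc(Cc3ccccc3OC(C)C)ccc2OC(C)C)c(OC)c2c(c1Cc1cc(Cc3ccccc3OC(C)C)ccc1OC(C)C)O[C@H](c1ccccc1)C(C(=O)OC(C)(C)C)C2=O
F10 | step 14 | 5-hydroxy-6,8-bis[2-hydroxy-5-(2-hydroxybenzyl)benzyl]-7-methoxy-4H-chromen-4-one | COc1c(Cc2cc(Cc3ccccc3O)ccc2O)c(O)c2c(c1Cc1cc(Cc3ccccc3O)ccc1O)occc2=O
A1 | alternative 1 | (2S)-5-hydroxy-7-methoxy-6,8-bis{2-(methoxymethoxy)-5-[2-(methoxymethoxy)benzyl]benzyl}-2-phenylchroman-4-one | COc1c(Cc2cc(Cc3ccccc3OCOC)ccc2OCOC)c(O)c2c(c1Cc1cc(Cc3ccccc3OCOC)ccc1OCOC)O[C@H](c1ccccc1)CC2=O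
A2 | alternative 1 | (2S)-6,8-bis[5-bromo-2-(methoxymethoxy)benzyl]-5-hydroxy-7-methoxy-2-phenylchroman-4-one | COc1c(Cc2cc(Br)ccc2OCOC)c(O)c2c(c1Cc1cc(Br)ccc1OCOC)O[C@H](c1ccccc1)CC2=O
A3 | alternative 1 | 1,3-dioxoisoindolin-2-yl 2-[2-(methoxymethoxy)phenyl]acetate | COCOc1ccccc1CC(=O)ON1C(=O)c2ccccc2C1=O
A4 | alternative 2 | (2S)-5-(benzyloxy)-7-methoxy-6,8-bis{2-(methoxymethoxy)-5-[2-(methoxymethoxy)benzyl]benzyl}-2-phenylchroman-4-one | COc1c(Cc2cc(Cc3ccccc3OCOC)ccc2OCOC)c(OCc2ccccc2)c2c(c1Cc1cc(Cc3ccccc3OCOC)ccc1OCOC)O[C@H](c1ccccc1)CC2=O
A5 | alternative 2 | 1-[2,6-bis(benzyloxy)-4-methoxy-3,5-bis{2-(methoxymethoxy)-5-[2-(methoxymethoxy)benzyl]benzyl}phenyl]-2-diazoethan-1-one | COc1c(Cc2cc(Cc3ccccc3OCOC)ccc2OCOC)c(OCc2ccccc2)c(C(=O)C=[N+]=[N-])c(OCc2ccccc2)c1Cc1cc(Cc2ccccc2OCOC)ccc1OCOC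
A6 | alternative 3 | 5-hydroxy-7-methoxy-6,8-bis{2-(methoxymethoxy)-5-[2-(methoxymethoxy)benzyl]benzyl}-2-phenyl-4H-chromen-4-one | COc1c(Cc2cc(Cc3ccccc3OCOC)ccc2OCOC)c(O)c2c(c1Cc1cc(Cc3ccccc3OCOC)ccc1OCOC)oc(-c1ccccc1)cc2=O
A7 | alternative 3 | 2-iodo-5-methoxy-4,6-bis{2-(methoxymethoxy)-5-[2-(methoxymethoxy)benzyl]benzyl}benzene-1,3-diol | COc1c(Cc2cc(Cc3ccccc3OCOC)ccc2OCOC)c(O)c(I)c(O)c1Cc1cc(Cc2ccccc2OCOC)ccc1OCOC
A8 | alternative 3 | phenylacetylene | C#Cc1ccccc1
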